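**Strategy.** Everything rests on cutting ring A (C1–C4, C4a, C8a), a cyclohexa-1,3-diene fused trans to ring B, back to an acyclic triene (numbering: C1 bears the propenyl group, C2 the acyl group). The methyl-bearing C4 is read as a masked ketone carbon: its enol ether (C4=C4a) is the dienophile, and a silylated 2-(methoxycarbonyl)diene (C3=C2–C1=C8a) is the diene. One thermal intramolecular inverse-demand Diels–Alder reaction closes rings A and B, makes C4a–C8a and C3–C4, and relays the one bought stereocentre (C7, from (S)-citronellal) to C4a and C8a; acid then expels Me3SiOEt across C3–C4, giving the C3=C4 double bond regiospecifically. The acylpyridone is attached afterwards by an aryllithium–aldehyde union.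

Key step: step 8

Remark on the chemistry: (4aS,7S,8aS) is the trans-fused, all-equatorial arrangement, so (S)-citronellal supplies C7. Enol ether 8 is carried as an E/Z mixture, because C4 becomes sp2 again in step 8.

Step 1
Reactants: 1 (S)-citronellal
Product: 2 (4S)-1,1-dibromo-4,8-dimethylnona-1,7-diene
Conditions: CBr4, PPh3, Zn, CH2Cl2, 0 °C to 23 °C
Reagents that add atoms: carbon tetrabromide, BrC(Br)(Br)Br
Why: Ramirez (Corey–Fuchs) dibromo-olefination turns the aldehyde carbon (future C8a) into a CH=CBr2 unit whose two bromides can later be replaced one after the other with defined geometry, and the remote stereocentre is untouched.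

Step 2
Reactants: 2 (4S)-1,1-dibromo-4,8-dimethylnona-1,7-diene
Product: 3 (4S)-7,7-dibromo-4-methylhept-6-enal
Conditions: O3, CH2Cl2/MeOH, −78 °C; then Me2S, −78 °C to 23 °C
Reagents that add atoms: ozone, [O-][O+]=O
Why: Ozonolysis should be selective for the electron-rich trisubstituted alkene over the electron-poor 1,1-dibromoalkene and gives the C4a aldehyde after reductive work-up.

Step 3
Reactants: 4 triphenylphosphine hydrobromide, 5 ethyl vinyl ether
Product: 6 (1-ethoxyethyl)triphenylphosphonium bromide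
Conditions: CH2Cl2, 0 °C to 23 °C
Reagents that add atoms: none
Why: Markovnikov addition of the phosphine hydrobromide to the vinyl ether through the oxocarbenium ion is a known way to alpha-alkoxyalkyl phosphonium salts.

Step 4
Reactants: 6 (1-ethoxyethyl)triphenylphosphonium bromide, 3 (4S)-7,7-dibromo-4-methylhept-6-enal
Product: 8 (4S)-1,1-dibromo-8-ethoxy-4-methylnona-1,7-diene (E/Z mixture at the enol ether), via phosphorus ylide 7 (not isolated)
Conditions: KN(SiMe3)2 (slightly less than 6), THF, −78 °C to −40 °C; then 3, −78 °C to 23 °C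
Reagents that add atoms: none
Why: Wittig olefination with the alpha-ethoxy ylide gives the enol ether of a methyl ketone at C4, and the ylide is preformed with a deficit of base so that no free amide dehydrobrominates the dibromoalkene.

Step 5
Reactants: 9 methyl 3-(trimethylsilyl)propiolate
Product: 10 methyl (E)-2-(tributylstannyl)-3-(trimethylsilyl)acrylate
Conditions: Bu3SnH, Pd(PPh3)4 (cat.), THF, 0 °C to 23 °C
Reagents that add atoms: tributyltin hydride, CCCC[SnH](CCCC)CCCC
Why: Palladium-catalysed syn-hydrostannation of an ynoate places tin alpha to the ester and hydrogen cis to tin, which fixes silicon trans to tin.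

Step 6
Reactants: 8 (4S)-1,1-dibromo-8-ethoxy-4-methylnona-1,7-diene, 10 methyl (E)-2-(tributylstannyl)-3-(trimethylsilyl)acrylate
Product: 11 methyl (2E,3Z,6S)-3-bromo-10-ethoxy-6-methyl-2-[(trimethylsilyl)methylidene]undeca-3,9-dienoate (ester carbon chain trans to the tether, bromine cis to it, silicon trans to C1)
Conditions: Pd2(dba)3 (cat.), P(2-furyl)3, CuI (cat.), DMF, 50 °C
Reagents that add atoms: none
Why: Stille coupling of a 1,1-dibromoalkene takes place selectively at the less hindered bromide trans to the alkyl chain with retention at both partners, so C2 ends trans to C8.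

Step 7
Reactants: 11 methyl (2E,3Z,6S)-3-bromo-10-ethoxy-6-methyl-2-[(trimethylsilyl)methylidene]undeca-3,9-dienoate, 12 (E)-prop-1-enylboronic acid
Product: 13 methyl (2Z,3E,6S)-10-ethoxy-6-methyl-3-[(E)-prop-1-enyl]-2-[(trimethylsilyl)methylidene]undeca-3,9-dienoate
Conditions: PdCl2(dppf) (cat.), K3PO4, THF/H2O, 45 °C
Reagents that add atoms: none
Why: Suzuki–Miyaura coupling with retention replaces the remaining bromide by the (E)-propenyl group, which therefore sits cis to the tether as the key step requires.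

Step 8
Reactants: 13 methyl (2Z,3E,6S)-10-ethoxy-6-methyl-3-[(E)-prop-1-enyl]-2-[(trimethylsilyl)methylidene]undeca-3,9-dienoate
Product: 15 methyl (4aS,7S,8aS)-4,7-dimethyl-1-[(E)-prop-1-enyl]-4a,5,6,7,8,8a-hexahydronaphthalene-2-carboxylate, via beta-ethoxysilane cycloadduct 14 (not isolated)
Conditions: toluene (0.005 M), BHT, 120 °C, sealed tube; then CSA (0.3 equiv), 23 °C
Reagents that add atoms: none
Why: On heating, the s-cis 2-(methoxycarbonyl)diene C3=C2–C1=C8a (LUMO lowered by the ester) and the tethered enol ether C4=C4a (HOMO raised by OEt) combine in a concerted, asynchronous intramolecular inverse-electron-demand Diels–Alder reaction that forms C4a–C8a and C3–C4 and leaves C1=C2; CSA then ionises the tertiary C4–OEt bond, the beta-silyl-stabilised cation loses Me3Si from C3, and C3=C4 appears with release of Me3SiOEt. The closest known reaction types are the intramolecular Diels–Alder reaction of 1,7,9-decatrienes to decalins, the use of enol ethers as alkyne equivalents towards electron-poor dienes, and the acid-promoted Peterson-type elimination of beta-alkoxysilanes. Ring B (C4a, C5 to C8, C8a) closes through the C4a–C8a bond with the four-carbon tether in a chair-like array, and ring A (C1 to C4, C4a, C8a) closes as the [4+2] ring in the fused mode. C4a and C8a are controlled by C7: its methyl group lies equatorial in the chair-like tether and so fixes the diene face that is attacked, and the anti (trans-fused) transition state should be preferred because the propenyl group on C1 crowds the tether in the syn (cis-fused) one, while C3 and C4 of the adduct need no control because both become sp2. The step needs chemoselectivity for the ester-bearing diene over the propenyl/C1=C8a diene (secured because the tether is cis to the propenyl group, so that diene cannot reach a productive s-cis geometry, and because only the ester-bearing diene is electron-poor), the bond pairing C4a–C8a with C3–C4 (enforced by the four-atom tether) and a regiospecific elimination (secured by the vicinal silicon/ethoxy pair, which leaves no choice of proton). The temperature is held near 120 °C and the solution dilute so that a 1,5-hydrogen shift in the cis-substituted diene and bimolecular dimerisation of the diene ester should not compete.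

Step 9
Reactants: 15 methyl (4aS,7S,8aS)-4,7-dimethyl-1-[(E)-prop-1-enyl]-4a,5,6,7,8,8a-hexahydronaphthalene-2-carboxylate
Product: 16 [(4aS,7S,8aS)-4,7-dimethyl-1-[(E)-prop-1-enyl]-4a,5,6,7,8,8a-hexahydronaphthalen-2-yl]methanol
Conditions: i-Bu2AlH, CH2Cl2, −78 °C; aqueous potassium sodium tartrate work-up
Reagents that add atoms: none
Why: Hydride reduction of the conjugated ester gives the primary allylic alcohol without touching the triene or the ring-fusion stereocentres.

Step 10
Reactants: 16 [(4aS,7S,8aS)-4,7-dimethyl-1-[(E)-prop-1-enyl]-4a,5,6,7,8,8a-hexahydronaphthalen-2-yl]methanol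
Product: 17 (4aS,7S,8aS)-4,7-dimethyl-1-[(E)-prop-1-enyl]-4a,5,6,7,8,8a-hexahydronaphthalene-2-carbaldehyde
Conditions: MnO2, CH2Cl2, 23 °C
Reagents that add atoms: none
Why: MnO2 oxidises the allylic alcohol chemoselectively to the aldehyde under neutral conditions that should not enolise towards C8a.

Step 11
Reactants: 18 5-bromo-2,4-dimethoxypyridine, 19 (4-methoxyphenyl)boronic acid
Product: 20 2,4-dimethoxy-5-(4-methoxyphenyl)pyridine
Conditions: Pd(PPh3)4 (cat.), K2CO3, 1,4-dioxane/H2O, 90 °C
Reagents that add atoms: none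
Why: Suzuki–Miyaura coupling at the only carbon–bromine bond places the aryl group on C5 of the pyridine.

Step 12
Reactants: 20 2,4-dimethoxy-5-(4-methoxyphenyl)pyridine
Product: 21 4-hydroxy-5-(4-hydroxyphenyl)pyridin-2(1H)-one
Conditions: 48% aq. HBr, AcOH, 110 °C
Reagents that add atoms: none
Why: Bromide cleaves all three protonated methyl ethers by SN2 attack at methyl, which allows the change to acid-labile protecting groups.

Step 13
Reactants: 21 4-hydroxy-5-(4-hydroxyphenyl)pyridin-2(1H)-one
Product: 22 2,4-bis(methoxymethoxy)-5-[4-(methoxymethoxy)phenyl]pyridine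
Conditions: MOMCl, Ag2CO3, toluene, 23 °C, dark
Reagents that add atoms: chloromethyl methyl ether, COCCl
Why: Silver-assisted alkylation with the hard electrophile MOMCl should take place on oxygen at all three sites, the silver salt steering the ambident pyridone to the 2-alkoxypyridine.

Step 14
Reactants: 22 2,4-bis(methoxymethoxy)-5-[4-(methoxymethoxy)phenyl]pyridine, 17 (4aS,7S,8aS)-4,7-dimethyl-1-[(E)-prop-1-enyl]-4a,5,6,7,8,8a-hexahydronaphthalene-2-carbaldehyde
Product: 24 [2,4-bis(methoxymethoxy)-5-[4-(methoxymethoxy)phenyl]pyridin-3-yl][(4aS,7S,8aS)-4,7-dimethyl-1-[(E)-prop-1-enyl]-4a,5,6,7,8,8a-hexahydronaphthalen-2-yl]methanol (both carbinol epimers), via aryllithium 23 (not isolated)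
Conditions: n-BuLi, THF, −78 °C to −30 °C; then 17, −78 °C; aq. NH4Cl
Reagents that add atoms: none
Why: Directed ortho-lithiation should occur at C3 between the two MOM ethers, and the aryllithium adds 1,2 to the aldehyde; the new carbinol stereocentre is not controlled and is removed in the next step.

Step 15
Reactants: 24 the carbinol from step 14
Product: 25 [2,4-bis(methoxymethoxy)-5-[4-(methoxymethoxy)phenyl]pyridin-3-yl][(4aS,7S,8aS)-4,7-dimethyl-1-[(E)-prop-1-enyl]-4a,5,6,7,8,8a-hexahydronaphthalen-2-yl]methanone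
Conditions: Dess–Martin periodinane, CH2Cl2, 0 °C to 23 °C
Reagents that add atoms: none
Why: Dess–Martin oxidation of the doubly activated secondary alcohol gives the aryl ketone under mild conditions that should not epimerise C8a.

Step 16
Reactants: 25 the ketone from step 15
Product: 26 Ilicicolin J
Conditions: TFA/CH2Cl2 (1:5), H2O (few equiv), 0 °C to 23 °C
Reagents that add atoms: none
Why: Acidic acetal cleavage removes the three MOM groups, and the freed 2-hydroxypyridine tautomerises to the 2-pyridone of the target.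

**Compound list**

1 | (S)-citronellal, (3S)-3,7-dimethyloct-6-enal | CC(C)=CCC[C@H](C)CC=O | starting material
2 | (4S)-1,1-dibromo-4,8-dimethylnona-1,7-diene | CC(C)=CCC[C@H](C)CC=C(Br)Br | intermediate
3 | (4S)-7,7-dibromo-4-methylhept-6-enal | O=CCC[C@H](C)CC=C(Br)Br | intermediate
4 | triphenylphosphine hydrobromide | [Br-].[PH+](c1ccccc1)(c1ccccc1)c1ccccc1 | starting material
5 | ethyl vinyl ether | C=COCC | starting material
6 | (1-ethoxyethyl)triphenylphosphonium bromide | CCOC(C)[P+](c1ccccc1)(c1ccccc1)c1ccccc1.[Br-] | intermediate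
7 | (1-ethoxyethylidene)triphenylphosphorane | CCOC(C)=P(c1ccccc1)(c1ccccc1)c1ccccc1 | intermediate (not isolated)
8 | (4S)-1,1-dibromo-8-ethoxy-4-methylnona-1,7-diene (E/Z mixture) | CCOC(C)=CCC[C@H](C)CC=C(Br)Br | intermediate
9 | methyl 3-(trimethylsilyl)propiolate | COC(=O)C#C[Si](C)(C)C | starting material
10 | methyl (E)-2-(tributylstannyl)-3-(trimethylsilyl)acrylate | CCCC[Sn](CCCC)(CCCC)/C(C(=O)OC)=C/[Si](C)(C)C | intermediate
11 | methyl (2E,3Z,6S)-3-bromo-10-ethoxy-6-methyl-2-[(trimethylsilyl)methylidene]undeca-3,9-dienoate | C[Si](C)(C)/C=C(C(=O)OC)/C(Br)=C/C[C@@H](C)CCC=C(C)OCC | intermediate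
12 | (E)-prop-1-enylboronic acid | C/C=C/B(O)O | starting material
13 | methyl (2Z,3E,6S)-10-ethoxy-6-methyl-3-[(E)-prop-1-enyl]-2-[(trimethylsilyl)methylidene]undeca-3,9-dienoate | C[Si](C)(C)/C=C(C(=O)OC)/C(/C=C/C)=C/C[C@@H](C)CCC=C(C)OCC | intermediate
14 | methyl (4aS,7S,8aS)-4-ethoxy-4,7-dimethyl-1-[(E)-prop-1-enyl]-3-(trimethylsilyl)-3,4,4a,5,6,7,8,8a-octahydronaphthalene-2-carboxylate (C3/C4 isomers) | C/C=C/C1=C(C(=O)OC)C([Si](C)(C)C)C(C)(OCC)[C@H]2CC[C@H](C)C[C@H]12 | intermediate (not isolated)
15 | methyl (4aS,7S,8aS)-4,7-dimethyl-1-[(E)-prop-1-enyl]-4a,5,6,7,8,8a-hexahydronaphthalene-2-carboxylate | C/C=C/C1=C(C(=O)OC)C=C(C)[C@H]2CC[C@H](C)C[C@H]12 | intermediate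
16 | [(4aS,7S,8aS)-4,7-dimethyl-1-[(E)-prop-1-enyl]-4a,5,6,7,8,8a-hexahydronaphthalen-2-yl]methanol | C/C=C/C1=C(CO)C=C(C)[C@H]2CC[C@H](C)C[C@H]12 | intermediate
17 | (4aS,7S,8aS)-4,7-dimethyl-1-[(E)-prop-1-enyl]-4a,5,6,7,8,8a-hexahydronaphthalene-2-carbaldehyde | C/C=C/C1=C(C=O)C=C(C)[C@H]2CC[C@H](C)C[C@H]12 | intermediate
18 | 5-bromo-2,4-dimethoxypyridine | COc1cc(OC)c(Br)cn1 | starting material
19 | (4-methoxyphenyl)boronic acid | COc1ccc(B(O)O)cc1 | starting material
20 | 2,4-dimethoxy-5-(4-methoxyphenyl)pyridine | COc1ccc(-c2cnc(OC)cc2OC)cc1 | intermediate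
21 | 4-hydroxy-5-(4-hydroxyphenyl)pyridin-2(1H)-one | O=c1cc(O)c(-c2ccc(O)cc2)c[nH]1 | intermediate
22 | 2,4-bis(methoxymethoxy)-5-[4-(methoxymethoxy)phenyl]pyridine | COCOc1ccc(-c2cnc(OCOC)cc2OCOC)cc1 | intermediate
23 | 3-lithio-2,4-bis(methoxymethoxy)-5-[4-(methoxymethoxy)phenyl]pyridine | [Li]c1c(OCOC)ncc(-c2ccc(OCOC)cc2)c1OCOC | intermediate (not isolated)
24 | [2,4-bis(methoxymethoxy)-5-[4-(methoxymethoxy)phenyl]pyridin-3-yl][(4aS,7S,8aS)-4,7-dimethyl-1-[(E)-prop-1-enyl]-4a,5,6,7,8,8a-hexahydronaphthalen-2-yl]methanol | C/C=C/C1=C(C(O)c2c(OCOC)ncc(-c3ccc(OCOC)cc3)c2OCOC)C=C(C)[C@H]2CC[C@H](C)C[C@H]12 | intermediate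
25 | [2,4-bis(methoxymethoxy)-5-[4-(methoxymethoxy)phenyl]pyridin-3-yl][(4aS,7S,8aS)-4,7-dimethyl-1-[(E)-prop-1-enyl]-4a,5,6,7,8,8a-hexahydronaphthalen-2-yl]methanone | C/C=C/C1=C(C(=O)c2c(OCOC)ncc(-c3ccc(OCOC)cc3)c2OCOC)C=C(C)[C@H]2CC[C@H](C)C[C@H]12 | intermediate
26 | Ilicicolin J, 3-{[(4aS,7S,8aS)-4,7-dimethyl-1-[(E)-prop-1-enyl]-4a,5,6,7,8,8a-hexahydronaphthalen-2-yl]carbonyl}-4-hydroxy-5-(4-hydroxyphenyl)pyridin-2(1H)-one | C/C=C/C1=C(C(=O)c2c(O)c(-c3ccc(O)cc3)c[nH]c2=O)C=C(C)[C@H]2CC[C@H](C)C[C@H]12 | target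

**Step count.** Total: 16 steps. Longest linear sequence: 11 steps (steps 1, 2, 4, 6, 7, 8, 9, 10, 14, 15, 16).

**Steps most likely to fail**

Step 8. The cycloaddition may be slow, because the new C3–C4 bond joins a silyl-bearing carbon to a fully substituted one. A 1,5-hydrogen shift or dimerisation of the diene could then overtake it, and the trans/cis ring-fusion selectivity may be incomplete. The fallback sets out from 8 and comes back at 15; it leaves the silicon out. Methyl propiolate is hydrostannylated (Bu3SnH, Pd(PPh3)4) to methyl 2-(tributylstannyl)acrylate F1. Coupling of F1 with 8 under the conditions of step 6 gives methyl (3Z,6S)-3-bromo-10-ethoxy-6-methyl-2-methylideneundeca-3,9-dienoate F2. Suzuki–Miyaura coupling with 12 gives methyl (3E,6S)-10-ethoxy-6-methyl-2-methylidene-3-[(E)-prop-1-enyl]undeca-3,9-dienoate F3. Its less hindered cycloaddition should proceed at lower temperature to methyl (4aS,7S,8aS)-4-ethoxy-4,7-dimethyl-1-[(E)-prop-1-enyl]-3,4,4a,5,6,7,8,8a-octahydronaphthalene-2-carboxylate F4. CSA in warm toluene then removes ethanol by an E1 path, the conjugated trienoate 15 being the thermodynamically favoured alkene.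

Step 6. Transmetalation of the hindered, electron-poor stannane may be slow, so that selectivity for the trans bromide is lost, double coupling occurs or the dibromoalkene is dehydrobrominated. The fallback sets out from 8 and comes back at 13; it reverses the polarity of the coupling and sets the geometry by a syn-hydrometalation. Treatment of 8 with n-BuLi (2 equiv, THF, −78 °C) gives (4S)-8-ethoxy-4-methylnon-7-en-1-yne F5. Sonogashira coupling with (E)-1-bromoprop-1-ene (PdCl2(PPh3)2, CuI, Et3N) gives (2E,7S)-11-ethoxy-7-methyldodeca-2,10-dien-4-yne F6. Palladium-catalysed syn-hydrostannation (Bu3SnH, PdCl2(PPh3)2), expected to place tin on the alkyne carbon next to the propenyl group, gives tributyl[(2E,4E,7S)-11-ethoxy-7-methyldodeca-2,4,10-trien-4-yl]stannane F7. Bromodestannylation of 10 (Br2, CH2Cl2, −78 °C) gives methyl (E)-2-bromo-3-(trimethylsilyl)acrylate F8, and Stille coupling of F7 with F8 (Pd2(dba)3, AsPh3, CuI) returns to 13.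

Step 14. Lithiation may also take place ortho to the aryl MOM ether or at C6 of the pyridine, or n-BuLi may add to the pyridine ring. The fallback sets out from 21 and comes back at 23; it places the lithium by bromine–lithium exchange. Bromination of 21 with NBS (DMF, 0 °C) at the most nucleophilic position C3 gives 3-bromo-4-hydroxy-5-(4-hydroxyphenyl)pyridin-2(1H)-one F9. MOMCl/Ag2CO3 as in step 13 gives 3-bromo-2,4-bis(methoxymethoxy)-5-[4-(methoxymethoxy)phenyl]pyridine F10. n-BuLi (THF, −78 °C) exchanges the bromine and gives aryllithium 23, which is used in step 14 as before.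

**Further compounds**

F1 | step 8 | methyl 2-(tributylstannyl)acrylate | C=C(C(=O)OC)[Sn](CCCC)(CCCC)CCCC
F2 | step 8 | methyl (3Z,6S)-3-bromo-10-ethoxy-6-methyl-2-methylideneundeca-3,9-dienoate | C=C(C(=O)OC)/C(Br)=C/C[C@@H](C)CCC=C(C)OCC
F3 | step 8 | methyl (3E,6S)-10-ethoxy-6-methyl-2-methylidene-3-[(E)-prop-1-enyl]undeca-3,9-dienoate | C=C(C(=O)OC)/C(/C=C/C)=C/C[C@@H](C)CCC=C(C)OCC
F4 | step 8 | methyl (4aS,7S,8aS)-4-ethoxy-4,7-dimethyl-1-[(E)-prop-1-enyl]-3,4,4a,5,6,7,8,8a-octahydronaphthalene-2-carboxylate | C/C=C/C1=C(C(=O)OC)CC(C)(OCC)[C@H]2CC[C@H](C)C[C@H]12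
F5 | step 6 | (4S)-8-ethoxy-4-methylnon-7-en-1-yne | CCOC(C)=CCC[C@H](C)CC#C
F6 | step 6 | (2E,7S)-11-ethoxy-7-methyldodeca-2,10-dien-4-yne | CCOC(C)=CCC[C@H](C)CC#C/C=C/C
F7 | step 6 | tributyl[(2E,4E,7S)-11-ethoxy-7-methyldodeca-2,4,10-trien-4-yl]stannane | CCOC(C)=CCC[C@H](C)C/C=C(\C=C\C)[Sn](CCCC)(CCCC)CCCC
F8 | step 6 | methyl (E)-2-bromo-3-(trimethylsilyl)acrylate | Br/C(C(=O)OC)=C/[Si](C)(C)C
F9 | step 14 | 3-bromo-4-hydroxy-5-(4-hydroxyphenyl)pyridin-2(1H)-one | O=c1[nH]cc(-c2ccc(O)cc2)c(O)c1Br
F10 | step 14 | 3-bromo-2,4-bis(methoxymethoxy)-5-[4-(methoxymethoxy)phenyl]pyridine | COCOc1ccc(-c2cnc(OCOC)c(Br)c2OCOC)cc1
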